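Count how much decay the links in each flask have suffered by the time you read it.

the same everywhere: first end groups 0.40 M
- Friday's: second end groups 0.44 M; one-sided end groups 4 mM; temperature 115 °C; run made earlier
- Monday's: second end groups 0.44 M; one-sided end groups 16 mM; temperature 126 °C; run made earlier
- Tuesday's: second end groups 0.88 M; one-sided end groups 8 mM; temperature 115 °C; run made earlier
- ash: second end groups 0.440 M; one-sided end groups 8.00 mM; at 110 °C until 2.0 min, from then on at 130 °C; time 6.0 min
- alder: second end groups 0.440 M; one-sided end groups 8.00 mM; at 130 °C throughout; time 2.0 min

| run | time / min | links / % | first end groups / % |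
|---|---|---|---|
| Friday's | 1.33 | 36 | 59 |
| Friday's | 2.50 | 32 | 56 |
| Friday's | 4.00 | 26 | 58 |
| Friday's | 5.00 | 25 | 58 |
| Friday's | 6.00 | 20 | 59 |
| Friday's | 8.00 | 14 | 57 |
| Monday's | 0.667 | 28 | 63 |
| Monday's | 1.00 | 22 | 62 |
| Monday's | 2.00 | 19 | 62 |
| Monday's | 2.50 | 13 | 63 |
| Monday's | 4.00 | 9 | 60 |
| Tuesday's | 0.667 | 53 | 39 |
| Tuesday's | 2.00 | 56 | 31 |
| Tuesday's | 3.00 | 47 | 30 |
| Tuesday's | 5.00 | 34 | 29 |
| Tuesday's | 8.00 | 28 | 31 |

(scatter of a reading: 1.5 percentage points)

- which of the two ends with the higher amount of links, in percent of the first end groups charged ("neither" if they lie within 2 percentage points) (ash / alder / neither)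
- links at the end, in percent of the first end groups charged, ash
- links at the end, in percent of the first end groups charged, alder

- the analysis behind the earlier runs scatters by 1.5 percentage points, standard deviation
- steps thought possible: first end groups + second end groups -> links; first end groups + one-sided end groups -> capped ends; second end groups -> decomposed reagent; links -> over-reaction product

Links fall from the first reading on in Friday's and Monday's runs, and links are counted here as fractions of the first end groups charged. Friday's go from 36 % to 14 %, a loss constant of 0.142 /min. Monday's go from 28 % to 9 %, which gives 0.341 /min. A straight line in the logarithm through these two readings gives me 0.0950 /min at 110 °C and 0.469 /min at 130 °C.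

Multiply each constant by the time spent at it and add. Ash gets 2.06 and alder gets 0.937. Call this number the decay exposure, a Damköhler number: e to the minus exposure is the fraction of links formed at the start still standing.

Ash has the higher exposure. With equal links formed, ash ends at 0.325 of alder's amount.

Is one number enough? Hold formation against it. Subtract the first end groups still standing and the one-sided charge, and Friday's run reads 41.0 % formed, while the hotter Monday's run reads 34.0 %. Take these as stand-ins for ash and alder. Their ratio, 1.21, is smaller than the survival ratio, 3.07. So I expect alder ahead, with ash at 5.20 % and alder at 13.3 %.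

The forecast says alder, with ash at 6.4 % and alder at 14 %: “Links then decay slowly.” My two numbers lie lower than its two.

The simulation gives alder, with ash at 5.15 % and alder at 12.3 %.

    first end groups + second end groups → links (k = 0.0340 /M/s, Ea = 81.0 kJ/mol)
    first end groups + one-sided end groups → capped ends (k = 1.90 /M/s, Ea = 64.0 kJ/mol)
    second end groups → decomposed reagent (k = 0.0150 /s, Ea = 119 kJ/mol)
    links → over-reaction product (k = 0.00130 /s, Ea = 120 kJ/mol)
    (constants at 110 °C)

Ash's links go to over-reaction product: with that step taken away, ash ends at 43.4 %, not 5.15 %, and the answer turns. Multiply that 43.4 % by e to the minus 2.06 and you get 5.53 %. The second flask is alder read at 80 s. Give back the exposure of the time saved, 0.312, and alder's 12.3 % grows to 16.8 %, against a simulated 17.2 %.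

(The runs are simulated from invented constants; the scatter is artificial.)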